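Read the target column of the oak run before anything else, and hold it against what is asked of gamma and epsilon.

all flasks: starting material 0.050 M
- elm: partner 0.024 M; scavenger 0.040 M; run made earlier
- oak: partner 0.095 M; scavenger 0.040 M; run made earlier
- gamma: partner 0.0475 M; scavenger 0.0400 M; time 10 h
- epsilon: partner 0.0475 M; scavenger 0.0400 M; time 20 h

- elm (time / h: starting material / %, intermediate / %, target / %): 0.417: 87.7, 10.6, 0.5; 1.33: 74.8, 24.0, 0.3; 2.50: 65.6, 32.9, 0.9; 3.00: 64.9, 32.9, 4.2; 5.00: 55.8, 37.5, 5.3; 6.00: 56.5, 37.9, 4.1; 8.00: 53.2, 38.6, 8.7
- oak (time / h: starting material / %, intermediate / %, target / %): 0.667: 47.5, 47.4, 0; 1.00: 38.8, 59.1, 1.6; 1.33: 28.9, 68.0, 2.3; 2.50: 13.7, 81.9, 5.5; 3.00: 10.0, 84.2, 7.2; 5.00: 1.7, 85.8, 14.3; 8.00: 0.7, 77.2, 21.5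

(scatter of a reading: 1 percentage point)

* which of these there is most of at the end, counted by the starting material in it, gamma (starting material / target / intermediate)
* which of these there is most of at the end, counted by the starting material in it, epsilon (starting material / target / intermediate)
* the largest of these amounts at the end, in percent of the starting material charged, gamma
* the largest of these amounts at the end, in percent of the starting material charged, epsilon



In the oak run, between 2.50 h and 8.00 h, the target climbs from 5.5 % to 21.5 % while the intermediate stands near 79.6 %. So I read a first-order loss of 0.0366 /h from the intermediate. The elm run, with a quarter of the partner, reads 0.0397 /h, close within the scatter. The oak figure gives 19.0 h, the half-life of the intermediate, the time in which this loss halves what stands.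

My bench rule is that the target overtakes the intermediate one half-life after the intermediate was made. The oak run had about half of its starting material left at 0.667 h. Gamma has half of that c(partner), so I allow twice the time, 1.33 h. The crossing then falls near 20.3 h, and the ratio of time to crossing marks the border: by this rule the intermediate leads below one, and the target takes the lead at one.

Gamma stands at 0.493 and epsilon at 0.986, so epsilon ends earlier than the crossing, but barely: the elm figure would put the crossing at 18.8 h, earlier than the end of epsilon. In gamma and epsilon c(partner) is smaller than c(starting material), so of these two the partner is the limiting reagent for making the intermediate. If its whole charge became intermediate at 1.33 h, I would get 69.2 % for gamma and 48.0 % for epsilon. That puts the whole charge in at the time I allowed for about half of it, so the target is reckoned early, and I commit to the intermediate in both.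

The forecast also names the intermediate for gamma and the intermediate for epsilon, which “stays the largest in both runs”, but at 64 % and 51 %. Its gamma figure is lower than mine, and its epsilon figure higher.

The flask gives the intermediate at 63.2 % in gamma and the intermediate at 49.1 % in epsilon, where the target stands at 40.8 %.

    intermediate → target (k = 1.00 × 10⁻⁵ /s)
    scavenger + released group → scavenged by-product (k = 0.0320 /M/s)
    starting material + released group ⇌ idle adduct, settled at all times (K = 7.20 /M)
    starting material + partner → intermediate + released group (k = 0.00360 /M/s)
    starting material → decomposition product (k = 2.40 × 10⁻⁸ /s)

Gamma has not come to rest at 10 h: 16 % of its starting material remains, and the intermediate is made at 0.508 of the rate at which it is used. In gamma, ten times the time lies 4.75 half-lives further on, which with no more intermediate made would take 63.2 % down to 2.35 %. The gamma flask then shows 3.44 % of intermediate and 91.3 % of target. Epsilon, 9.50 half-lives on and again with no more made, would fall to 0.0679 %. The epsilon flask shows 0.119 % of intermediate and 94.9 % of target.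

(The runs were computed for substances that don't exist; noise was put on by code.)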